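(The numbers belong to no real substance; the rest is arithmetic.)

The side step that eats target speeds up more with heat than the coupling that makes it: from the coldest flask to the hottest, the side step gains a factor 28 and coupling a factor 11.

the same everywhere: starting material 0.20 M; coupling partner 0.600 M; time 2.0 d
- Saturday's: temperature 65 °C
- Tuesday's: temperature 50 °C
- Wednesday's: temperature 20 °C
- Thursday's: temperature 35 °C

* which flask leads in amount of target, in percent of the starting material charged ("all alike" within 1.5 percentage points) (Saturday's / Tuesday's / Wednesday's / Thursday's / all alike)
* how much target is there at the end, in percent of the starting material charged: Saturday's
* how much target is there at the end, in percent of the starting material charged: Tuesday's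
* how much target is there at the end, in percent of the starting material charged: Wednesday's
* how much target is there at the end, in percent of the starting material charged: Thursday's

- a species is counted by the starting material in it: one side product counts as two
- amounts and yields of target count crystals too
- given per volume of solution although it is solid: crystals
- the list of constants is for 50 °C, to be carried to other temperatures by the activation energies

    starting material + coupling partner → target, rate k1*[starting material]^2*[coupling partner] (k1 = 0.80 /M²/h, Ea1 = 44.0 kJ/mol)
    starting material + target → side product (k2 = 1.0 /M/h, Ea2 = 61.0 kJ/mol)
    crystals ⇌ target, rate k3*(cs3 - [target]) while solid is left; crystals form when [target] > cs3 (cs3 = 29 mM, k3 = 0.92 /h)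
    coupling partner → decomposed reagent (k4 = 0.080 /h, Ea4 = 118 kJ/mol)
    (constants at 50 °C)

Target is made in one step and eaten in another, so we compare two times and set the partner's decay and the crystals aside for this reckoning. The coupling time τc is the charged starting material divided by its opening rate of coupling, which is 2.32 d for Wednesday's at 20 °C. The side time τs is the life of dissolved target against the charged starting material, the inverse of the side step's constant times that charge: 2.13 d for Wednesday's.

We carry their ratio τs/τc, for Wednesday's 0.917: the balance share ρ, a selectivity factor, which is the part of the charge standing as dissolved target at which making and side loss are equal while starting material and partner stand at their charges. Thursday's has 0.653, Tuesday's 0.480 and Saturday's 0.363. As the charges are used, ρ is multiplied by the part left of each. So we commit to a ranking, not to percentages: Wednesday's first, then Thursday's, Tuesday's and Saturday's.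

The forecast named Wednesday's, with 0% for Saturday's, 2.5% for Tuesday's, 29.5% for Wednesday's and 28.5% for Thursday's, holding that in the cold flasks “the partner survives and crystals shield the target”.

The simulation puts Wednesday's in front, with 32.1% for Wednesday's, 26.9% for Thursday's, 2.64% for Tuesday's and 0% for Saturday's, the order of our ρ.

At 2.00 d, ρ multiplied by the parts left gives 38.6% for Wednesday's, above its dissolved target of 14.8%, so in Wednesday's flask making still outruns side loss. For Thursday's it gives 9.75%, below its dissolved target of 14.4%, so in Thursday's flask side loss outruns making.

Wednesday's flask charged with 0.24 M of partner has, at the same temperature, ρ scaled with the partner to 0.367. That neighbour gives 14.6% of target at 2.00 d, against 32.1% for Wednesday's.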